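## Retrosynthetic overview

1. The (2Z)-enoate (C2=C3) is cut by Still–Gennari olefination back to aldehyde 11, which comes from ethyl ester 10 by partial reduction.
2. The 6E olefin and the C4–C5 bond come from a Johnson–Claisen rearrangement of secondary allylic alcohol 8, made from the prenyl terminus of chroman 5 by a photochemical singlet-oxygen ene reaction and O-demethylation.
3. The chroman ring (the only ring formed; the arene is bought) is closed at O1–C8a by a photochemical ipso-substitution of an aryl OMe by the tertiary OH of 4.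
4. The C4–C4a bond comes from hydroboration of (R)-linalool 1 and B-alkyl Suzuki coupling with aryl bromide 2.
5. The only stereocentre is the carbinol carbon of (R)-linalool; its C–O bond is never broken.

Assumption: (R)-(−)-linalool (≥97% ee), aryl bromide 2 and methyl 2-[bis(2,2,2-trifluoroethoxy)phosphoryl]propanoate are bought as catalogue chemicals; the final ee equals that of the linalool.

## Route

Step 1
Reactants: 1 (R)-linalool; 2 2-bromo-1,5-dimethoxy-3-methylbenzene
Product: 4 (3R)-1-(2,4-dimethoxy-6-methylphenyl)-3,7-dimethyloct-6-en-3-ol, via B-alkyl-9-BBN borane 3 (not isolated)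
Conditions: 1 (1.25 equiv), 9-BBN (1.4 equiv), THF, 0 °C → rt, 4 h; then 2 (1.0 equiv), Pd(OAc)2 (3 mol %), SPhos (6 mol %), 3 M aq K3PO4 (3 equiv), 65 °C, 14 h
Reagents that add atoms: 9-BBN (9-borabicyclo[3.3.1]nonane), [H]B1C2CCCC1CCC2 (adds the boryl group of 3; no heavy atom of it remains in 4)
Why: 9-BBN hydroborates the monosubstituted vinyl group anti-Markovnikov far faster than the trisubstituted alkene, and the B-alkyl Suzuki–Miyaura coupling with SPhos tolerates the di-ortho-substituted, electron-rich aryl bromide and the free tertiary OH; the stereocentre is not touched.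

Step 2
Reactants: 4 (3R)-1-(2,4-dimethoxy-6-methylphenyl)-3,7-dimethyloct-6-en-3-ol
Product: 5 (2R)-7-methoxy-2,5-dimethyl-2-(4-methylpent-3-en-1-yl)chromane
Conditions: 3,6-di-tert-butyl-9-mesityl-10-phenylacridinium BF4 (5 mol %), DCE/HFIP 9:1 (0.02 M), 450 nm LEDs, N2, 25 °C, 24 h; no H-atom donor added
Reagents that add atoms: none
Why: Proposed new method: intramolecular cation-radical-accelerated SNAr of an aryl methyl ether by a tertiary alcohol. The excited acridinium (E*red about +2.1 V) oxidises the dialkoxyarene of 4 (about +1.3–1.4 V, well below the trisubstituted alkene at about +1.9 V) to its radical cation, whose SOMO has large coefficients at both OMe-bearing carbons. The tethered OH adds at the ortho C–OMe carbon through a six-membered transition state, the mixed-ketal radical loses MeOH (HFIP-assisted) to give the radical cation of 5, and the acridinyl radical reduces it, so the cycle is redox-neutral. Without an H-atom donor the competing alkene hydroetherification cannot turn over, and the O–C(quaternary) bond is never broken, so configuration is retained. Closest known reaction type: acridinium-photocatalysed cation-radical-accelerated SNAr of methoxyarenes by azoles, amines and cyanide, and anodic ipso-alkoxylation of alkoxyarenes; ring closure by a tertiary alcohol to an aryl tert-alkyl ether has not been shown.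

Step 3
Reactants: 5 (2R)-7-methoxy-2,5-dimethyl-2-(4-methylpent-3-en-1-yl)chromane
Product: 7 5-[(2S)-7-methoxy-2,5-dimethylchroman-2-yl]-2-methylpent-1-en-3-ol (C3 epimers), via allylic hydroperoxide 6 (not isolated)
Conditions: O2 (1 atm), TPP (0.5 mol %), CH2Cl2, white LEDs, 0 °C, 2 h; then PPh3 (1.2 equiv), 0 °C → rt; chromatography removes the tertiary-alcohol regioisomer
Reagents that add atoms: dioxygen, O=O
Why: The Schenck ene reaction of singlet oxygen takes an H from a geminal methyl of the trisubstituted alkene and delivers the secondary hydroperoxide with an isopropenyl group (about 1:1 with the separable tertiary regioisomer), which PPh3 reduces; the dialkoxyarene reacts far more slowly with 1O2, and the new carbinol centre is a throw-away epimer mixture erased in step 5.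

Step 4
Reactants: 7 5-[(2S)-7-methoxy-2,5-dimethylchroman-2-yl]-2-methylpent-1-en-3-ol
Product: 8 (2S)-2-(3-hydroxy-4-methylpent-4-en-1-yl)-2,5-dimethylchroman-7-ol (epimers at the carbinol)
Conditions: EtSNa (6 equiv), DMF, 140 °C, 4 h; 1 M HCl work-up
Reagents that add atoms: none
Why: Thiolate SN2 demethylation of the aryl methyl ether is possible only at the O–CH3 carbon, since the tertiary alkyl aryl ether of the chroman cannot undergo SN2, and it is done here because no ester or aldehyde is present yet.

Step 5
Reactants: 8 (2S)-2-(3-hydroxy-4-methylpent-4-en-1-yl)-2,5-dimethylchroman-7-ol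
Product: 10 ethyl (4E)-7-[(2R)-7-hydroxy-2,5-dimethylchroman-2-yl]-4-methylhept-4-enoate, via mixed ketene acetal 9 (not isolated)
Conditions: MeC(OEt)3 (8 equiv), EtCO2H (0.1 equiv), 140 °C, 3 h, EtOH distilled off; then 1 M HCl/THF, rt, 15 min
Reagents that add atoms: triethyl orthoacetate, CC(OCC)(OCC)OCC
Why: In the Johnson–Claisen rearrangement, acid-catalysed exchange and loss of two EtOH give ketene acetal 9, which rearranges through a chair with the chroman-bearing chain equatorial (the axial alternative suffers a 1,3-diaxial clash with OEt), giving the 6E trisubstituted olefin in ≥98:2; the acidic work-up returns any aryl orthoester to the phenol.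

Step 6
Reactants: 10 ethyl (4E)-7-[(2R)-7-hydroxy-2,5-dimethylchroman-2-yl]-4-methylhept-4-enoate
Product: 11 (4E)-7-[(2R)-7-hydroxy-2,5-dimethylchroman-2-yl]-4-methylhept-4-enal
Conditions: DIBAL-H (2.2 equiv), CH2Cl2, −78 °C, 1 h; MeOH, then aq Rochelle salt
Reagents that add atoms: none
Why: Partial reduction of an aliphatic ester with DIBAL-H at −78 °C stops at the aldehyde oxidation level; the first equivalent is consumed by the phenol O–H, and olefins and chroman are inert.

Step 7
Reactants: 11 (4E)-7-[(2R)-7-hydroxy-2,5-dimethylchroman-2-yl]-4-methylhept-4-enal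
Product: 12 methyl (2Z,6E)-9-[(2R)-7-hydroxy-2,5-dimethylchroman-2-yl]-2,6-dimethylnona-2,6-dienoate
Conditions: (CF3CH2O)2P(O)CH(CH3)CO2Me (2.4 equiv), KHMDS (2.3 equiv), 18-crown-6 (5 equiv), THF, −78 °C, 30 min; then 11, −78 °C, 2 h; aq NH4Cl
Reagents that add atoms: methyl 2-[bis(2,2,2-trifluoroethoxy)phosphoryl]propanoate, COC(=O)C(C)P(=O)(OCC(F)(F)F)OCC(F)(F)F
Why: In the Still–Gennari olefination the electron-poor phosphonate with dissociated K+ eliminates fast from the kinetic adduct and gives the (Z)-α-methyl enoate (typically ≥15:1, minor E isomer removed by chromatography); the excess anion deprotonates the phenol, and the 6E olefin and the stereocentre are untouched.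

## Compound list

Descriptors R/S at the chroman or carbinol carbon change only through CIP priorities; the spatial arrangement is that of 1 throughout.

1 | (R)-(−)-linalool, (3R)-3,7-dimethylocta-1,6-dien-3-ol | CC(C)=CCC[C@@](C)(O)C=C | starting material
2 | 2-bromo-1,5-dimethoxy-3-methylbenzene | COc1cc(C)c(Br)c(OC)c1 | starting material
3 | (3S)-1-(9-borabicyclo[3.3.1]nonan-9-yl)-3,7-dimethyloct-6-en-3-ol | CC(C)=CCC[C@@](C)(O)CCB1C2CCCC1CCC2 | intermediate (not isolated)
4 | (3R)-1-(2,4-dimethoxy-6-methylphenyl)-3,7-dimethyloct-6-en-3-ol | CC(C)=CCC[C@@](C)(O)CCc1c(C)cc(OC)cc1OC | intermediate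
5 | (2R)-7-methoxy-2,5-dimethyl-2-(4-methylpent-3-en-1-yl)chromane | CC(C)=CCC[C@]1(C)CCc2c(C)cc(OC)cc2O1 | intermediate
6 | (2S)-2-(3-hydroperoxy-4-methylpent-4-en-1-yl)-7-methoxy-2,5-dimethylchromane, epimers at C3' | CC(=C)C(OO)CC[C@]1(C)CCc2c(C)cc(OC)cc2O1 | intermediate (not isolated)
7 | 5-[(2S)-7-methoxy-2,5-dimethylchroman-2-yl]-2-methylpent-1-en-3-ol, epimers at C3 | CC(=C)C(O)CC[C@]1(C)CCc2c(C)cc(OC)cc2O1 | intermediate
8 | (2S)-2-(3-hydroxy-4-methylpent-4-en-1-yl)-2,5-dimethylchroman-7-ol, epimers at C3' | CC(=C)C(O)CC[C@]1(C)CCc2c(C)cc(O)cc2O1 | intermediate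
9 | (2S)-2-{3-[(1-ethoxyethenyl)oxy]-4-methylpent-4-en-1-yl}-2,5-dimethylchroman-7-ol, epimers at C3' | CCOC(=C)OC(CC[C@]1(C)CCc2c(C)cc(O)cc2O1)C(C)=C | intermediate (not isolated)
10 | ethyl (4E)-7-[(2R)-7-hydroxy-2,5-dimethylchroman-2-yl]-4-methylhept-4-enoate | CCOC(=O)CC/C(C)=C/CC[C@]1(C)CCc2c(C)cc(O)cc2O1 | intermediate
11 | (4E)-7-[(2R)-7-hydroxy-2,5-dimethylchroman-2-yl]-4-methylhept-4-enal | O=CCC/C(C)=C/CC[C@]1(C)CCc2c(C)cc(O)cc2O1 | intermediate
12 | methyl (2Z,6E)-9-[(2R)-7-hydroxy-2,5-dimethylchroman-2-yl]-2,6-dimethylnona-2,6-dienoate (CNP0319148.1) | COC(=O)/C(C)=C\CC/C(C)=C/CC[C@]1(C)CCc2c(C)cc(O)cc2O1 | target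

## Step count and risks

Total step count: 7. Longest linear sequence: 7 (1 → 12).

The three steps most likely to fail:

Step 2 (the proposed photochemical ring closure). The tertiary OH may add too slowly to the arene radical cation, or benzylic oxidation may compete. The fallback uses known Pd-catalysed aryl C–O coupling and sets out from 1. Commercial 1-bromo-3-methoxy-5-methylbenzene is iodinated para to the methoxy group (NIS, cat. TFA, MeCN, rt) to give 1-bromo-2-iodo-5-methoxy-3-methylbenzene F1. Borane 3, made from 1 as in step 1, is coupled with F1 selectively at the C–I bond (Pd(dppf)Cl2, aq K3PO4, THF, 50 °C) to give (3R)-1-(2-bromo-4-methoxy-6-methylphenyl)-3,7-dimethyloct-6-en-3-ol F2. Intramolecular etherification of the tertiary alcohol (Pd(OAc)2, 2-(di-tert-butylphosphino)-1,1'-binaphthyl, Cs2CO3, toluene, 80 °C) then closes the ring with retention and comes back to the route at 5.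

Step 3 (singlet-oxygen ene reaction). The regioselectivity is only about 1:1, and the electron-rich arene may quench or react with 1O2. The fallback sets out from 5 and is not photochemical. Epoxidation of the trisubstituted alkene (mCPBA, NaHCO3, CH2Cl2, 0 °C) gives (2S)-2-[2-(3,3-dimethyloxiran-2-yl)ethyl]-7-methoxy-2,5-dimethylchromane F3 as an epimer mixture. Base-induced epoxide-to-allylic-alcohol isomerisation with proton removal from a methyl group (Et2Al-TMP, toluene, 0 °C, or Al(OiPr)3, toluene, reflux) gives the secondary isopropenyl carbinol and comes back to the route at 7.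

Step 7 (Still–Gennari olefination on the free-phenol aldehyde). The phenoxide may lower conversion or erode the Z:E ratio. The fallback sets out from 11 and builds the Z-enoate by stereospecific cross-coupling instead of olefination. Corey–Fuchs dibromo-olefination (CBr4, PPh3, Et3N, CH2Cl2, 0 °C) gives (2R)-2-[(3E)-8,8-dibromo-4-methylocta-3,7-dien-1-yl]-2,5-dimethylchroman-7-ol F4. Trans-selective Negishi monomethylation (MeZnCl, 2.5 equiv, Pd(DPEphos)Cl2, THF, 0 °C → rt) replaces the bromine trans to the chain and gives (2R)-2-[(3E,7Z)-8-bromo-4-methylnona-3,7-dien-1-yl]-2,5-dimethylchroman-7-ol F5. Pd-catalysed methoxycarbonylation with retention of geometry (PdCl2(PPh3)2, CO 1 atm, MeOH, Et3N, 60 °C) places CO2Me cis to the chain and comes back to the route at 12.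

## Further compounds

F1 | step 2 | 1-bromo-2-iodo-5-methoxy-3-methylbenzene | COc1cc(C)c(I)c(Br)c1
F2 | step 2 | (3R)-1-(2-bromo-4-methoxy-6-methylphenyl)-3,7-dimethyloct-6-en-3-ol | CC(C)=CCC[C@@](C)(O)CCc1c(C)cc(OC)cc1Br
F3 | step 3 | (2S)-2-[2-(3,3-dimethyloxiran-2-yl)ethyl]-7-methoxy-2,5-dimethylchromane, epoxide epimers | CC1(C)OC1CC[C@]1(C)CCc2c(C)cc(OC)cc2O1
F4 | step 7 | (2R)-2-[(3E)-8,8-dibromo-4-methylocta-3,7-dien-1-yl]-2,5-dimethylchroman-7-ol | BrC(Br)=CCC/C(C)=C/CC[C@]1(C)CCc2c(C)cc(O)cc2O1
F5 | step 7 | (2R)-2-[(3E,7Z)-8-bromo-4-methylnona-3,7-dien-1-yl]-2,5-dimethylchroman-7-ol | C/C(Br)=C/CC/C(C)=C/CC[C@]1(C)CCc2c(C)cc(O)cc2O1
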